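**Plan**

- Enabling feature: the pyridone ring of the 4-quinolone carries C4=O, C3–H and the side chain on C2. This pattern equals C3, the 3-methyl carbon and C2 of a 2-alkyl-3-methylindole once the methyl carbon is inserted between C3 and C2.
- Retrosynthetic cuts, in order: the quinolone C2–C3 bond (back to an acetyl/anilide pair, i.e. to the indole C2=C3 bond); the side-chain bond between the ring-bound CH2 and the next CH2; the two C–CH3 bonds of the carbinol.
- Forward: ester 1 and MeMgBr 2 give bromo carbinol 4, which is silylated to 5. The chain is joined to the 2-methyl group of 2,3-dimethylindole 6 to give indole 11 (benzene and pyrrole rings purchased). The pyridone ring is the only ring made, by oxidative ring expansion of 11 to 16.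
- Stereochemistry: none to set. The stereocentres of the transient species 12, 13 and 15 are racemic and are destroyed within the same step.

Key step: step 4

Assumption: the target has no stereocentre and no stereogenic double bond, so there is no enantiomer to select; it is treated as the 4(1H)-quinolone tautomer as drawn.

**Route**

Step 1
Reactants: 1 methyl 11-bromoundecanoate; 2 methylmagnesium bromide
Product: 4 12-bromo-2-methyldodecan-2-ol, via 12-bromododecan-2-one 3 (not isolated)
Conditions: MeMgBr (2.5 equiv, Et2O solution), THF, 0 °C → rt; then sat. aq NH4Cl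
Reagents that add atoms: methylmagnesium bromide (compound 2), C[Mg]Br
Why: Double Grignard addition to the ester through methyl ketone 3 should give the tertiary carbinol, because an unactivated primary alkyl bromide is inert to MeMgBr at or below room temperature without a transition-metal catalyst.

Step 2
Reactants: 4 12-bromo-2-methyldodecan-2-ol
Product: 5 [(12-bromo-2-methyldodecan-2-yl)oxy]trimethylsilane
Conditions: TMSCl (1.5 equiv), imidazole (2.5 equiv), CH2Cl2, 0 °C → rt
Reagents that add atoms: chlorotrimethylsilane, C[Si](C)(C)Cl
Why: O-silylation with the small trimethylsilyl group proceeds even on a tertiary hydroxyl and removes the acidic O–H before the carbanion step, while the resulting hindered silyl ether should resist organolithium attack at low temperature yet fall off in dilute acid.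

Step 3
Reactants: 6 2,3-dimethyl-1H-indole; 5 [(12-bromo-2-methyldodecan-2-yl)oxy]trimethylsilane
Product: 11 2-methyl-13-(3-methyl-1H-indol-2-yl)tridecan-2-ol, via lithium N-carboxylate 7 (not isolated), via lithiomethyl dianion 8 (not isolated), via alkylated N-carboxylate 9 (not isolated), via silyl ether indole 10 (not isolated)
Conditions: 6 (1.2 equiv), n-BuLi (1.2 equiv), THF, −78 °C; CO2 (g), then removal of excess CO2 under vacuum/Ar; t-BuLi (1.25 equiv), THF, −78 → −20 °C; 5 (1.0 equiv), −78 °C → rt; then 1 M aq HCl/THF, rt
Reagents that add atoms: none
Why: Lateral lithiation–alkylation of a 2-methylindole under in situ CO2 protection should work because the lithium N-carboxylate blocks nitrogen and directs t-BuLi to the adjacent, aza-allylic 2-CH3 (the 3-CH3 is neither directed nor activated), the resulting primary carbanion displaces the primary bromide by SN2, and the acidic work-up removes both CO2 (spontaneous decarboxylation of the indole-1-carboxylic acid) and the trimethylsilyl ether.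

Step 4
Reactants: 11 2-methyl-13-(3-methyl-1H-indol-2-yl)tridecan-2-ol
Product: 16 2-(12-hydroxy-12-methyltridecyl)quinolin-4(1H)-one, via hydroperoxyindolenine 12 (not isolated), via dioxetane 13 (not isolated), via keto amide 14 (not isolated), via carbinolamine 15 (not isolated)
Conditions: t-BuOK (5 equiv), O2 (1 atm), DMF, 0 °C → rt until 11 is consumed; then Ar purge, 60 °C; aq NH4Cl
Reagents that add atoms: dioxygen, O=O
Why: In this Winterfeldt oxidation, t-BuOK deprotonates the indole N–H and the ambident anion traps O2 at C3 to give hydroperoxide 12, whose peroxide oxygen adds to the C2=N bond (dioxetane 13) and fragments with cleavage of the former C2–C3 bond to the N-(2-acetylphenyl)amide 14. Under the same base the acetyl enolate attacks the amide carbonyl (Camps condensation, 6-(enolendo)-exo-trig) to give carbinolamine 15, which loses water to the vinylogous amide 16, so the pyridone ring and the quinolone C2–C3 bond arise in a single closure. The closest known reactions are the t-BuOK/O2/DMF ring expansion of tetrahydrocarbazoles and tetrahydro-β-carbolines to 4-quinolones, and the Witkop cleavage followed by Camps cyclisation of 2,3-dialkylindoles. No stereocentre has to be controlled, since those of 12, 13 and 15 are racemic and disappear on fragmentation or dehydration. The selectivity needed is closure through the methyl ketone enolate and not through the amide α-methylene (which would lead to a 3-alkyl-4-methyl-2-quinolone); it is secured by the far higher acidity of the aryl methyl ketone under excess alkoxide and by the stabilised 4-quinolone anion that results. The tertiary hydroxyl cannot be oxidised and rides through as its alkoxide, and the switch to argon before warming keeps the acetyl enolate of 14 from further autoxidation.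

**Compound list**

1 | methyl 11-bromoundecanoate | COC(=O)CCCCCCCCCCBr | starting material
2 | methylmagnesium bromide | C[Mg]Br | starting material
3 | 12-bromododecan-2-one | CC(=O)CCCCCCCCCCBr | intermediate (not isolated)
4 | 12-bromo-2-methyldodecan-2-ol | CC(C)(O)CCCCCCCCCCBr | intermediate
5 | [(12-bromo-2-methyldodecan-2-yl)oxy]trimethylsilane | CC(C)(O[Si](C)(C)C)CCCCCCCCCCBr | intermediate
6 | 2,3-dimethyl-1H-indole | Cc1[nH]c2ccccc2c1C | starting material
7 | lithium 2,3-dimethyl-1H-indole-1-carboxylate | Cc1c(C)c2ccccc2n1C(=O)[O-].[Li+] | intermediate (not isolated)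
8 | lithium 2-(lithiomethyl)-3-methyl-1H-indole-1-carboxylate | [Li]Cc1c(C)c2ccccc2n1C(=O)[O-].[Li+] | intermediate (not isolated)
9 | lithium 3-methyl-2-{12-methyl-12-[(trimethylsilyl)oxy]tridecyl}-1H-indole-1-carboxylate | Cc1c(CCCCCCCCCCCC(C)(C)O[Si](C)(C)C)n(C(=O)[O-])c2ccccc12.[Li+] | intermediate (not isolated)
10 | 3-methyl-2-{12-methyl-12-[(trimethylsilyl)oxy]tridecyl}-1H-indole | Cc1c(CCCCCCCCCCCC(C)(C)O[Si](C)(C)C)[nH]c2ccccc12 | intermediate (not isolated)
11 | 2-methyl-13-(3-methyl-1H-indol-2-yl)tridecan-2-ol | Cc1c(CCCCCCCCCCCC(C)(C)O)[nH]c2ccccc12 | intermediate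
12 | 13-(3-hydroperoxy-3-methyl-3H-indol-2-yl)-2-methyltridecan-2-ol (racemic) | CC1(OO)C(CCCCCCCCCCCC(C)(C)O)=Nc2ccccc12 | intermediate (not isolated)
13 | 13-(2,3-epidioxy-3-methyl-2,3-dihydro-1H-indol-2-yl)-2-methyltridecan-2-ol (cis-fused 1,2-dioxetane across C2–C3, racemic) | CC12OOC1(CCCCCCCCCCCC(C)(C)O)Nc1ccccc12 | intermediate (not isolated)
14 | N-(2-acetylphenyl)-13-hydroxy-13-methyltetradecanamide | CC(=O)c1ccccc1NC(=O)CCCCCCCCCCCC(C)(C)O | intermediate (not isolated)
15 | 2-hydroxy-2-(12-hydroxy-12-methyltridecyl)-2,3-dihydroquinolin-4(1H)-one (racemic) | CC(C)(O)CCCCCCCCCCCC1(O)CC(=O)c2ccccc2N1 | intermediate (not isolated)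
16 | 2-(12-hydroxy-12-methyltridecyl)quinolin-4(1H)-one | CC(C)(O)CCCCCCCCCCCc1cc(=O)c2ccccc2[nH]1 | target

**Count**

Total steps: 4. Longest linear sequence: 4 steps (1 → 4 → 5 → 11 → 16); indole 6 enters at step 3.

**Steps most likely to fail**

Step 4 (ring expansion). The fragmentation of the C3 hydroperoxide may stall or divert (reduction to the 3-hydroxyindolenine, or tautomerisation toward the side-chain α-carbon). The acetyl enolate may be oxygenated further before it cyclises, or ring closure may proceed through the amide α-methylene. The fallback sets out from 11 and comes back at 16, and separates cleavage from cyclisation. Indole 11 would be cleaved by ozonolysis (O3, CH2Cl2/MeOH, −78 °C; Me2S; Witkop-type cleavage), and keto amide 14 would be isolated and purified. It would then be closed in a separate, oxygen-free Camps cyclisation (NaOH, 1,4-dioxane, 110 °C, or t-BuOK, t-BuOH, 80 °C, under argon) to give 16. No compound outside the list is needed.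

Step 3 (chain attachment). Lateral deprotonation may be incomplete, the carbanion may act as a base toward the bromide (elimination), or the silyl group may be transferred to carbon. The fallback sets out from bromide 5 and comes back at 10, and forms a C=C bond by Wittig olefination in place of the SN2 alkylation. Bromide 5 would be heated with PPh3 in MeCN to give [11-methyl-11-(trimethylsilyloxy)dodecyl]triphenylphosphonium bromide F2. F2 (2.2 equiv) with KHMDS (2.2 equiv) in THF at −78 °C would then be combined with purchased 3-methyl-1H-indole-2-carbaldehyde F1, the first equivalent of base being consumed by the indole N–H. This should give 3-methyl-2-[(1Z)-12-methyl-12-(trimethylsilyloxy)tridec-1-en-1-yl]-1H-indole F3, the alkene geometry being irrelevant. Hydrogenation (H2, Pd/C, EtOAc) would give silyl ether indole 10, and 1 M HCl/THF would then give 11.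

Step 2 (silyl protection). Silylation of the hindered tertiary hydroxyl may be sluggish, and the trimethylsilyl group may be lost by hydrolysis during isolation or storage. The fallback sets out from bromo carbinol 4 and comes back at 11, and uses no covalent protecting group. Carbinol 4 would be deprotonated with n-BuLi (1.0 equiv, THF, −78 °C) to lithium 12-bromo-2-methyldodecan-2-olate F4. This solution would be added to dianion 8, generated as in step 3, to give dilithium 3-methyl-2-(12-methyl-12-oxidotridecyl)-1H-indole-1-carboxylate F5. Work-up with 1 M HCl should release 11 directly.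

**Further compounds**

F0 | step 4 | none | none
F1 | step 3 | 3-methyl-1H-indole-2-carbaldehyde (purchased) | Cc1c(C=O)[nH]c2ccccc12
F2 | step 3 | [11-methyl-11-(trimethylsilyloxy)dodecyl]triphenylphosphonium bromide | CC(C)(O[Si](C)(C)C)CCCCCCCCCC[P+](c1ccccc1)(c1ccccc1)c1ccccc1.[Br-]
F3 | step 3 | 3-methyl-2-[(1Z)-12-methyl-12-(trimethylsilyloxy)tridec-1-en-1-yl]-1H-indole | Cc1c(/C=C\CCCCCCCCCC(C)(C)O[Si](C)(C)C)[nH]c2ccccc12
F4 | step 2 | lithium 12-bromo-2-methyldodecan-2-olate | CC(C)([O-])CCCCCCCCCCBr.[Li+]
F5 | step 2 | dilithium 3-methyl-2-(12-methyl-12-oxidotridecyl)-1H-indole-1-carboxylate | Cc1c(CCCCCCCCCCCC(C)(C)[O-])n(C(=O)[O-])c2ccccc12.[Li+].[Li+]
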